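**Plan**
Retrosynthesis: the acid is freed last from a tert-butyl ester. The diosphenol and C10–H come from a 1(10)-en-3-one by C2 hydroxylation and ketol-to-diosphenol tautomerisation. Ring A is then cut at C4–C5 and contracted to a five-membered 3-ethynyl-3-carbinol.
Enabling feature: in ring A the methylene-bearing C4 lies between the C3 carbonyl and the quaternary C5. This is the retron of a 1,2-shift of C5 from a C3 carbinol onto an activated C4≡C18 alkyne.
Further cuts: C3–C4 (acetylide addition), C7–O and C8–H (epoxide-to-ketone hydride shift, then reduction), C8–C17 (enol triflate methylation), C9–C20 and C9–C11 (two dienolate alkylations of a commercial bicyclic enedione).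
Forward order: ring B and the five-membered ring are bought together. The side chain, made from (R)-citronellic acid, and then the methyl group go onto C9. Ring B is decorated next, and the five-membered ring is enlarged to ring A last.
Stereochemistry: C5 comes from the enedione and C13 from citronellic acid. C19 and the β side chain shield the β face, so MeI (C9), peracid (C7/C8) and hydride (C7) all arrive from the α face. A suprafacial hydride shift sets C8. C10 is set last under thermodynamic control, because only the cis-decalin places C11, C17 and OAc equatorial.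

Key step: step 15

Remark: clerodane numbering is used (ring A = C1–C5, C10; ring B = C5–C10; chain C11–C16 on C9; C17 on C8; C18 = exocyclic CH2 on C4; C19 on C5; C20 on C9). β is the face of C19. In the hydrindane intermediates the five-membered ring holds C1, C2, C3, C5 and C10 and lacks C4.

Step 1
Reactants: 1 (R)-citronellic acid [(3R)-3,7-dimethyloct-6-enoic acid]
Product: 2 tert-butyl (3R)-3,7-dimethyloct-6-enoate
Conditions: Cl3CC(=NH)OtBu (2 equiv), CH2Cl2–cyclohexane, 25 °C
Reagents that add atoms: tert-butyl 2,2,2-trichloroacetimidate, CC(C)(C)OC(=N)C(Cl)(Cl)Cl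
Why: The acid protonates the imidate and is O-alkylated by the released tert-butyl cation (imidate esterification), giving an ester that should resist the later bases, hydrides and organometallics and that leaves under acid in step 17, while C13 is untouched.

Step 2
Reactants: 2 tert-butyl (3R)-3,7-dimethyloct-6-enoate
Product: 3 (4R)-6-tert-butoxy-4-methyl-6-oxohexanoic acid
Conditions: RuCl3 (2 mol %), NaIO4 (4 equiv), MeCN–EtOAc–H2O, 25 °C
Reagents that add atoms: sodium periodate, [Na+].[O-]I(=O)(=O)=O
Why: RuO4 made in situ cleaves the trisubstituted C=C bond oxidatively (catalytic ruthenium tetroxide cleavage) to the acid and acetone without touching the ester or C13.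

Step 3
Reactants: 3 (4R)-6-tert-butoxy-4-methyl-6-oxohexanoic acid
Product: 4 tert-butyl (3S)-5-iodo-3-methylpentanoate
Conditions: PhI(OAc)2 (0.6 equiv), I2 (0.6 equiv), cyclohexane, tungsten lamp, reflux
Reagents that add atoms: iodine, II
Why: Hunsdiecker-type iododecarboxylation with a hypervalent iodine oxidant (O–I homolysis, loss of CO2, iodine capture by the primary radical) removes exactly the one carbon that makes the iodide carbon C11, and C13 keeps its geometry although its descriptor changes to S.

Step 4
Reactants: 5 (7aS)-7a-methyl-2,3,7,7a-tetrahydro-1H-indene-1,5(6H)-dione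
Product: 6 C3 ethylene ketal of 5, (7a'S)-7a'-methyl-2',3',7',7a'-tetrahydrospiro[1,3-dioxolane-2,1'-inden]-5'(6'H)-one
Conditions: 2-ethyl-2-methyl-1,3-dioxolane (solvent), TsOH·H2O (5 mol %), 25 °C
Reagents that add atoms: 2-ethyl-2-methyl-1,3-dioxolane, CCC1(C)OCCO1
Why: Acid-catalysed exchange ketalisation picks the saturated cyclopentanone carbonyl (C3) over the less electrophilic conjugated C8 carbonyl, a standard differentiation of this enedione, so C3 is masked during the enolate chemistry.

Step 5
Reactants: 6 C3 ethylene ketal of 5; 4 tert-butyl (3S)-5-iodo-3-methylpentanoate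
Product: 7 9-alkyl enone ketal (6 carrying on C9 the (3R)-5-tert-butoxy-3-methyl-5-oxopentyl chain C11–C15)
Conditions: NaH (1.0 equiv), DMSO–THF, 25 °C; then 4, 25 °C
Reagents that add atoms: none
Why: Under equilibrating conditions the enone gives the extended C8–C9–C10–C1 dienolate, which the primary iodide alkylates at its α-carbon C9 (dienolate α-alkylation), and the monoalkylated product returns to conjugation, so no stereocentre is formed.

Step 6
Reactants: 7 9-alkyl enone ketal
Product: 8 8-ketone ketal with quaternary C9 (C20 α, C11 chain β) and a C1=C10 double bond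
Conditions: KOtBu (1.3 equiv), MeI (3 equiv), t-BuOH–THF, 0 → 25 °C
Reagents that add atoms: iodomethane, CI
Why: Deconjugative α-alkylation of the extended dienolate, in which iodomethane attacks C9 from the α face anti to the axial C19 methyl on C5, sets the quaternary C9 and leaves the double bond at C1=C10.

Step 7
Reactants: 8 8-ketone ketal
Product: 9 C7=C8 enol triflate of 8
Conditions: KN(SiMe3)2 (1.1 equiv), THF, −78 °C; PhNTf2, −78 → 0 °C
Reagents that add atoms: N-phenylbis(trifluoromethanesulfonimide), O=S(=O)(N(c1ccccc1)S(=O)(=O)C(F)(F)F)C(F)(F)F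
Why: C9 is quaternary, so the ketone can enolise only towards C7, and O-sulfonylation of this single enolate gives the C7=C8 enol triflate.

Step 8
Reactants: 9 C7=C8 enol triflate
Product: 10 8-methyl-1(10),7-diene ketal
Conditions: MeMgBr (1.5 equiv), Fe(acac)3 (5 mol %), THF–NMP, −30 °C
Reagents that add atoms: methylmagnesium bromide, C[Mg]Br
Why: Iron-catalysed Kumada-type cross-coupling of alkenyl triflates with MeMgBr is fast at low temperature, should spare the tert-butyl ester and the ketal, and puts C17 on C8.

Step 9
Reactants: 10 8-methyl-1(10),7-diene ketal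
Product: 11 7α,8α-epoxide of 10
Conditions: mCPBA (1.0 equiv), NaHCO3, CH2Cl2, −20 °C
Reagents that add atoms: 3-chloroperbenzoic acid, OOC(=O)c1cccc(Cl)c1
Why: Prilezhaev epoxidation should come from the α face because the β face carries the axial C19 and C11, and it should prefer C7=C8 over C1=C10, which is flanked by two quaternary carbons and inductively deactivated by the homoallylic ketal oxygens.

Step 10
Reactants: 11 7α,8α-epoxide
Product: 12 7-ketone ketal with 8α-methyl (8β-H)
Conditions: BF3·OEt2 (0.3 equiv), CH2Cl2, −78 °C, then Et3N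
Reagents that add atoms: none
Why: Meinwald rearrangement, in which the Lewis acid opens the epoxide at tertiary C8 and the β-oriented C7–H migrates suprafacially to the β face of C8 anti to the departing α-oxygen, sets C8 (H β, C17 α) and places the carbonyl at C7.

Step 11
Reactants: 12 7-ketone ketal
Product: 13 7β-alcohol ketal
Conditions: NaBH4, MeOH–CH2Cl2, −20 °C
Reagents that add atoms: none
Why: The β-face approach to C7 is blocked by the syn-axial C19 and C11, so hydride should arrive from the α face and give the axial 7β-alcohol, and the low temperature should outrun enolisation at C8.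

Step 12
Reactants: 13 7β-alcohol ketal
Product: 14 7β-acetate ketal
Conditions: Ac2O (10 equiv), DMAP (1 equiv), Et3N, ClCH2CH2Cl, 60 °C
Reagents that add atoms: acetic anhydride, CC(=O)OC(C)=O
Why: DMAP-catalysed acylation under forcing conditions is chosen because the axial 7β-hydroxyl lies between the syn-axial C19 and C11, and C7 keeps its configuration since only the O–H bond reacts.

Step 13
Reactants: 14 7β-acetate ketal
Product: 15 7β-acetoxy-1(10)-en-3-one (hydrindenone with free C3 ketone)
Conditions: TsOH·H2O (10 mol %), acetone–H2O (10:1), 40 °C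
Reagents that add atoms: water, O
Why: Acid-catalysed ketal hydrolysis frees the C3 ketone under conditions mild enough for the acetate and the tert-butyl ester, and C1=C10 should stay out of conjugation because the trisubstituted ring-fusion alkene is the more stable isomer in this hydrindenone.

Step 14
Reactants: 15 7β-acetoxy-1(10)-en-3-one
Product: 16 3α-ethynyl-3β-ol
Conditions: HC≡CH, n-BuLi, THF, −78 °C; CeCl3, −78 °C; then 15, −78 °C
Reagents that add atoms: acetylene, C#C
Why: The weakly basic cerium acetylide adds 1,2 to the easily enolised β,γ-unsaturated ketone rather than deprotonating C2 (organocerium carbonyl addition), approaches C3 from the α face anti to C19 to give the 3β-alcohol, and at −78 °C should leave the hindered acetate and the tert-butyl ester alone.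

Step 15
Reactants: 16 3α-ethynyl-3β-ol
Product: 17 tert-butyl 7β-acetoxy-3-oxocleroda-1(10),4(18)-dien-15-oate
Conditions: (4-CF3C6H4)3PAuCl (5 mol %), AgSbF6 (5 mol %), 4 Å molecular sieves, CH2Cl2, 25 °C
Reagents that add atoms: none
Why: Proposed new method: cationic monovalent gold binds the terminal C4≡C18 alkyne and builds charge at the internal carbon C4, the C3–C5 σ-bond, pushed by the C3 hydroxyl lone pair, shifts to C4 anti to gold (semipinacol 1,2-shift), C3 becomes the ketone, and protodeauration of the C18 vinyl-gold by the released proton leaves the exocyclic methylene. The closest known reaction type is the gold-catalysed ring expansion of 1-alkynylcyclopropanols and 1-alkynylcyclobutanols to 2-alkylidenecycloalkanones, and halonium-induced versions already enlarge 1-(haloethynyl)cyclopentanols to cyclohexanones, so only the pairing of gold with a five-membered carbinol is new, and here the alkyne-to-enone energy gain and the relief of the cyclopentene fused at sp2 C10 supply the driving force. Ring A is not closed by a cyclisation but grows from five to six atoms by insertion of C4 between C3 and C5 (1,2-alkyl migration, no new ring-closing mode). No new stereocentre is formed: C3 is erased and the migrating quaternary C5 keeps its configuration because the shift is suprafacial, so the configuration bought with 5 passes into ring A. The step needs migration of C5 rather than C2, which the higher migratory aptitude of the fully substituted allylic C5 secures, and activation of the alkyne in preference to C1=C10, acetate and ester, which the alkynophilic catalyst and the bridged strain of any enyne cyclisation secure.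

Step 16
Reactants: 17 tert-butyl 7β-acetoxy-3-oxocleroda-1(10),4(18)-dien-15-oate
Product: 19 tert-butyl 7β-acetoxy-2-hydroxy-3-oxo-cis-cleroda-1,4(18)-dien-15-oate (10β-H), via 2α-hydroxy-1(10)-en-3-one ketol 18 (not isolated)
Conditions: KN(SiMe3)2 (1.05 equiv), THF, −78 °C; 2-(phenylsulfonyl)-3-phenyloxaziridine, −78 °C; AcOH; then DBU (0.2 equiv), CH2Cl2, 25 °C
Reagents that add atoms: 2-(phenylsulfonyl)-3-phenyloxaziridine, O=S(=O)(c1ccccc1)N1OC1c1ccccc1
Why: Enolate hydroxylation with an N-sulfonyloxaziridine takes place at C2, the only enolisable and doubly activated position, and the β,γ-unsaturated ketol then tautomerises through its dienediol to the conjugated, hydrogen-bonded diosphenol with protonation at C10 under thermodynamic control, which favours 10β-H because only the cis-decalin can flip ring B so that C11, C17 and the acetate become equatorial, whereas the trans isomer would hold C19, C11 and the acetate syn-axial.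

Step 17
Reactants: 19 tert-butyl 7β-acetoxy-2-hydroxy-3-oxo-cis-cleroda-1,4(18)-dien-15-oate
Product: 20 target, (5S,7S,8S,9R,10R,13R)-7-acetoxy-2-hydroxy-3-oxocleroda-1,4(18)-dien-15-oic acid
Conditions: CF3CO2H–CH2Cl2 (1:4), 0 → 25 °C
Reagents that add atoms: none
Why: Acidolysis of the tert-butyl ester (loss of 2-methylpropene through the tert-butyl cation) frees the acid without touching the acetate, and the acidic medium lets any remaining 10α-H isomer equilibrate through the dienediol to the cis-fused target.

**Compound list**
1 | (R)-citronellic acid | CC(C)=CCC[C@@H](C)CC(=O)O | starting material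
2 | tert-butyl (3R)-3,7-dimethyloct-6-enoate | CC(C)=CCC[C@@H](C)CC(=O)OC(C)(C)C | intermediate
3 | (4R)-6-tert-butoxy-4-methyl-6-oxohexanoic acid | OC(=O)CC[C@@H](C)CC(=O)OC(C)(C)C | intermediate
4 | tert-butyl (3S)-5-iodo-3-methylpentanoate | ICC[C@@H](C)CC(=O)OC(C)(C)C | intermediate
5 | (7aS)-7a-methyl-2,3,7,7a-tetrahydro-1H-indene-1,5(6H)-dione | O=C1CCC2=CC(=O)CC[C@]12C | starting material
6 | C3 ethylene ketal of 5 | O1CCOC12CCC3=CC(=O)CC[C@]23C | intermediate
7 | 9-alkyl enone ketal (C11–C15 chain on C9) | O1CCOC12CCC3=C(CC[C@@H](C)CC(=O)OC(C)(C)C)C(=O)CC[C@]23C | intermediate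
8 | 8-ketone ketal, C20 α, chain β, C1=C10 | O1CCOC12CC=C3[C@@](C)(CC[C@@H](C)CC(=O)OC(C)(C)C)C(=O)CC[C@]23C | intermediate
9 | C7=C8 enol triflate of 8 | O1CCOC12CC=C3[C@@](C)(CC[C@@H](C)CC(=O)OC(C)(C)C)C(OS(=O)(=O)C(F)(F)F)=CC[C@]23C | intermediate
10 | 8-methyl-1(10),7-diene ketal | O1CCOC12CC=C3[C@@](C)(CC[C@@H](C)CC(=O)OC(C)(C)C)C(C)=CC[C@]23C | intermediate
11 | 7α,8α-epoxide of 10 | O1CCOC12CC=C3[C@@](C)(CC[C@@H](C)CC(=O)OC(C)(C)C)[C@]4(C)O[C@@H]4C[C@]23C | intermediate
12 | 7-ketone ketal, 8α-methyl, 8β-H | O1CCOC12CC=C3[C@@](C)(CC[C@@H](C)CC(=O)OC(C)(C)C)[C@H](C)C(=O)C[C@]23C | intermediate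
13 | 7β-alcohol ketal | O1CCOC12CC=C3[C@@](C)(CC[C@@H](C)CC(=O)OC(C)(C)C)[C@H](C)[C@@H](O)C[C@]23C | intermediate
14 | 7β-acetate ketal | O1CCOC12CC=C3[C@@](C)(CC[C@@H](C)CC(=O)OC(C)(C)C)[C@H](C)[C@@H](OC(C)=O)C[C@]23C | intermediate
15 | 7β-acetoxy-1(10)-en-3-one (five-membered ring ketone) | O=C1CC=C2[C@@](C)(CC[C@@H](C)CC(=O)OC(C)(C)C)[C@H](C)[C@@H](OC(C)=O)C[C@]12C | intermediate
16 | 3α-ethynyl-3β-ol | C#C[C@]1(O)CC=C2[C@@](C)(CC[C@@H](C)CC(=O)OC(C)(C)C)[C@H](C)[C@@H](OC(C)=O)C[C@]12C | intermediate
17 | tert-butyl 7β-acetoxy-3-oxocleroda-1(10),4(18)-dien-15-oate | C=C1C(=O)CC=C2[C@@](C)(CC[C@@H](C)CC(=O)OC(C)(C)C)[C@H](C)[C@@H](OC(C)=O)C[C@]12C | intermediate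
18 | 2α-hydroxy-1(10)-en-3-one ketol (2α assumed; the centre is erased in the same step) | C=C1C(=O)[C@H](O)C=C2[C@@](C)(CC[C@@H](C)CC(=O)OC(C)(C)C)[C@H](C)[C@@H](OC(C)=O)C[C@]12C | intermediate
19 | tert-butyl ester of the target | C=C1C(=O)C(O)=C[C@@H]2[C@@](C)(CC[C@@H](C)CC(=O)OC(C)(C)C)[C@H](C)[C@@H](OC(C)=O)C[C@]12C | intermediate
20 | target acid | C=C1C(=O)C(O)=C[C@@H]2[C@@](C)(CC[C@@H](C)CC(=O)O)[C@H](C)[C@@H](OC(C)=O)C[C@]12C | target

Total step count: 17. Longest linear sequence: 16 steps (steps 1–3, then 5–17).

**Steps most likely to fail**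
Step 15: the 1,2-shift from an almost unstrained five-membered carbinol may be too slow. Hydration, Meyer–Schuster isomerisation or catalyst decay could then take over. The fallback sets out from 16 and comes back at 17. Compound 16 would be brominated at the alkyne terminus (NBS, AgNO3 cat., acetone) to the bromoalkyne carbinol F1. With I2 and PhI(OH)OTs in MeCN, F1 should undergo the known iodonium-induced enlargement of 1-(haloethynyl)cyclopentanols to the (Z)-bromoiodomethylidene ketone F2. Zn in AcOH–THF would then remove both halogens to give 17.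

Step 10: the C8 cation may be diverted by a Wagner–Meerwein shift of a C9 substituent or by ring contraction (shift of C6) in place of the hydride shift. C8 may also epimerise through the enol. The fallback sets out from 11 and comes back at 13. Compound 11 would be isomerised with Et2Al(TMP) in toluene at 0 °C (proton loss from C17) to the 7α-hydroxy-8(17)-ene allylic alcohol F3. MnO2 would oxidise this to the α-methylene ketone F4. Luche reduction (NaBH4, CeCl3·7H2O, MeOH) from the α face would give the 7β-allylic alcohol F5. Hydrogenation with [Ir(cod)(PCy3)(py)]PF6 under H2 in CH2Cl2 would reach 13. In that hydrogenation the 7β-hydroxyl should steer hydrogen to the β face of C8 and the hindered C1=C10 bond should stay.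

Step 9: site selectivity between the two trisubstituted alkenes may be poor. The fallback sets out from 8 and comes back at 12, so steps 7 to 10 are left out. The potassium enolate of 8 would be hydroxylated with 2-(phenylsulfonyl)-3-phenyloxaziridine from the α face to the 7α-hydroxy-8-ketone F6, a reaction in which no alkene competes. MeLi–CeCl3 would add to C8 from the α face to give the 8α-methyl-7α,8β-diol F7. A pinacol rearrangement (BF3·OEt2, CH2Cl2, −40 °C) would then ionise the tertiary C8–OH and move the β-oriented C7–H to C8 to give 12.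

**Further compounds**
F1 | step 15 | 3α-(bromoethynyl)-3β-ol | BrC#C[C@]1(O)CC=C2[C@@](C)(CC[C@@H](C)CC(=O)OC(C)(C)C)[C@H](C)[C@@H](OC(C)=O)C[C@]12C
F2 | step 15 | (Z)-18-bromo-18-iodo analogue of 17 | I/C(Br)=C1\C(=O)CC=C2[C@@](C)(CC[C@@H](C)CC(=O)OC(C)(C)C)[C@H](C)[C@@H](OC(C)=O)C[C@]12C
F3 | step 10 | 7α-hydroxy-8(17)-ene ketal | O1CCOC12CC=C3[C@@](C)(CC[C@@H](C)CC(=O)OC(C)(C)C)C(=C)[C@H](O)C[C@]23C
F4 | step 10 | 8(17)-en-7-one ketal | O1CCOC12CC=C3[C@@](C)(CC[C@@H](C)CC(=O)OC(C)(C)C)C(=C)C(=O)C[C@]23C
F5 | step 10 | 7β-hydroxy-8(17)-ene ketal | O1CCOC12CC=C3[C@@](C)(CC[C@@H](C)CC(=O)OC(C)(C)C)C(=C)[C@@H](O)C[C@]23C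
F6 | step 9 | 7α-hydroxy-8-ketone ketal | O1CCOC12CC=C3[C@@](C)(CC[C@@H](C)CC(=O)OC(C)(C)C)C(=O)[C@H](O)C[C@]23C
F7 | step 9 | 8α-methyl-7α,8β-diol ketal | O1CCOC12CC=C3[C@@](C)(CC[C@@H](C)CC(=O)OC(C)(C)C)[C@@](C)(O)[C@H](O)C[C@]23C
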